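**Structure check and assumptions**
- Daucane numbering is used throughout. C1 is the quaternary ring-fusion carbon (bears Me-15). C2 and C3 are CH2. C4 is C(OH)(i-Pr). C5 is the ring-fusion CH. C6 is CH–O-acyl. C7 is CH2. C8(Me)–C9 is the epoxide. C10 is CH2.
- The SMILES decodes to (1R,4R,5S,6S,8R,9S), a trans-fused hydroazulene. The β face carries 15-Me, 4-OH and H-6. The α face carries H-5, i-Pr, the 6-O-acyl group and the epoxide O.
- Assumption: the absolute sense of induction of the two chiral catalysts (IDPi-A in step 1, HBTM in step 4) is assigned provisionally. Both antipodes are equally accessible, and the one that gives the drawn product is used.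

**Retrosynthetic overview**
1. The target comes from α-face epoxidation of C8=C9 and C6-O-acylation of 12. The oxirane is the last ring formed.
2. The seven-membered ring comes from RCM (C8=C9) of a trans-1,2-disubstituted cyclopentane. The C6–C7 bond and C6 stereocentre come from chelation-controlled methallylation of β-hydroxy aldehyde 9.
3. The five-membered ring (C4–C5 bond, C4 and C5 stereocentres) comes from isothiourea-catalysed aldol-lactonisation of keto acid 6 to bicyclic β-lactone 7.
4. Keto acid 6 comes from C-acylation and retro-Claisen opening of a sacrificial ring, (R)-3-allyl-3-methylcyclopentanone 3.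
5. The C1 quaternary centre and C1–C10 bond come from a new catalytic enantioselective conjugate Hosomi–Sakurai allylation of 3-methylcyclopentenone.

**Route**

Step 1
Reactants: 1 3-methylcyclopent-2-en-1-one; 2 allyltrimethylsilane
Product: 3 (R)-3-allyl-3-methylcyclopentan-1-one, formed via its TMS enol ether, which is not isolated
Conditions: IDPi-A (2 mol %), 2 (2 equiv), PhMe, −40 → −20 °C; then 1 M HCl/THF, 0 °C. IDPi-A is a new confined (S,S)-imidodiphosphorimidate acid built from two (S)-BINOL units, with 3,3′-(9,9-dimethylfluoren-2-yl) groups and N–SO2C6F5 inner groups.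
Reagents that add atoms: allyltrimethylsilane, C=CC[Si](C)(C)C
Why: Proposed new method: enantioselective conjugate Hosomi–Sakurai allylation of an unactivated β-alkyl cyclic enone under silylium/chiral-counteranion catalysis, in which the acid is silylated in situ by 2 (loss of propene), TMS–IDPi silylates the enone oxygen to give a 1-siloxy-3-methylcyclopentenyl cation held in the confined chiral anion, allyl-TMS attacks the β-carbon through an open SE2′ transition state on the one exposed face (forming C1–C10 and the C1 quaternary centre), and the β-silyl cation returns TMS+ to the anion to release the silyl enol ether and close the cycle; 1,4-selectivity is inherent to allylsilane/enone pairs, and the closest known reaction types are the racemic stoichiometric TiCl4 Sakurai conjugate allylation, Tf2NH/TMSNTf2-catalysed variants, and IDPi-catalysed asymmetric Mukaiyama–Michael additions and aldehyde allylations.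

Step 2
Reactants: 3; 4 isobutyryl chloride
Product: 5 (4S)-4-allyl-4-methyl-2-(2-methylpropanoyl)cyclopentan-1-one, obtained as a mixture of C2 epimers and enol forms
Conditions: MgBr2·OEt2 (2.5 equiv), i-Pr2NEt (3 equiv), 4 (1.2 equiv), CH2Cl2, 0 °C → rt; 1 M HCl work-up
Reagents that add atoms: isobutyryl chloride, CC(C)C(=O)Cl
Why: In this soft-enolisation C-acylation (crossed Claisen type) only the unhindered α-CH2 remote from the quaternary carbon is acylated, the product is trapped as its Mg chelate, and the new α-centre is irrelevant because it is destroyed in step 3.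

Step 3
Reactants: 5
Product: 6 (3R)-3-allyl-3,7-dimethyl-6-oxooctanoic acid
Conditions: 2 M aq NaOH, EtOH, 60 °C; then HCl to pH 2
Reagents that add atoms: sodium hydroxide/water, [Na+].[OH-] / O
Why: In this retro-Claisen cleavage of a 2-acylcyclopentanone, hydroxide adds to the ring carbonyl rather than the i-Pr-shielded exocyclic one and expels the isopropyl-ketone enolate, which unrolls the ring into the C6–C5–C1–C2–C3–C4 chain without touching C1.

Step 4
Reactants: 6
Product: 7 (1R,2R,5R)-2-allyl-5-isopropyl-2-methyl-6-oxabicyclo[3.2.0]heptan-7-one, a cis-fused β-lactone with the lactone ring and 2-Me on one face and allyl, H-1 and i-Pr on the other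
Conditions: TsCl (1.3 equiv), (R)-HBTM (20 mol %), LiCl (1 equiv), i-Pr2NEt (4 equiv), CH2Cl2, slow addition of 6, rt, 24–48 h
Reagents that add atoms: none
Why: In this nucleophile-catalysed aldol-lactonisation the chiral (Z)-acylammonium enolate adds through its unshielded face to the Li-activated ketone (C4–C5 bond), only the aldolate with C4–O cis to C5–C6 can close to the β-lactone (which makes the hindered aldol irreversible), and A1,3 strain places the small Me "inside", so Me ends cis and allyl trans to C6 (matched with the catalyst).

Step 5
Reactants: 7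
Product: 8 (1R,2S,3R)-3-allyl-2-(hydroxymethyl)-1-isopropyl-3-methylcyclopentan-1-ol
Conditions: LiAlH4, Et2O, 0 °C
Reagents that add atoms: none
Why: Hydride reduction of the strained lactone proceeds by acyl–oxygen cleavage, so the C4–O bond and all three stereocentres are retained and the allyl group is inert.

Step 6
Reactants: 8
Product: 9 (1R,2R,5R)-2-allyl-5-hydroxy-5-isopropyl-2-methylcyclopentane-1-carbaldehyde
Conditions: Dess–Martin periodinane, NaHCO3, CH2Cl2, 0 °C → rt
Reagents that add atoms: none
Why: Dess–Martin oxidation touches only the primary alcohol, the buffered neutral medium avoids retro-aldol and E1cB elimination, and C5 already has the thermodynamically preferred configuration (CHO trans to i-Pr and allyl).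

Step 7
Reactants: 9; 10 tributyl(2-methylallyl)stannane
Product: 11 (1R,2S,3R)-3-allyl-2-[(1S)-1-hydroxy-3-methylbut-3-en-1-yl]-1-isopropyl-3-methylcyclopentan-1-ol
Conditions: MgBr2·OEt2 (3 equiv), CH2Cl2, −78 °C; 10 (2.5 equiv), −78 → −20 °C; aq KF work-up
Reagents that add atoms: tributyl(2-methylallyl)stannane, C=C(C)C[Sn](CCCC)(CCCC)CCCC
Why: In this Keck-type chelation-controlled allylstannane addition, Mg(II) ties 4-O and the aldehyde O into a six-membered chelate cis-fused to the cyclopentane, the carbonyl face syn to C1 and its cis 15-Me is blocked, and attack anti to C1 (past H-5) gives (6S), which becomes the 6α-OH.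

Step 8
Reactants: 11
Product: 12 (3R,3aS,4S,8aR)-3-isopropyl-6,8a-dimethyl-1,2,3,3a,4,5,8,8a-octahydroazulene-3,4-diol
Conditions: Hoveyda–Grubbs II (5 mol %), 1,4-benzoquinone (10 mol %), PhMe (3 mM), 80 °C
Reagents that add atoms: none
Why: Ring-closing metathesis of the monosubstituted and 1,1-disubstituted alkenes on trans-vicinal arms closes the unstrained trans-fused cycloheptene with the trisubstituted C8=C9 bond, free alcohols are tolerated, and no stereocentre is affected.

Step 9 (side branch)
Reactants: 13 4-hydroxybenzoic acid
Product: 14 4-(tert-butyldimethylsilyloxy)benzoic acid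
Conditions: TBSCl (2.3 equiv), imidazole, DMF, rt; then K2CO3, THF/MeOH/H2O, rt; citric acid
Reagents that add atoms: TBSCl, CC(C)(C)[Si](C)(C)Cl
Why: Bis-silylation followed by selective hydrolysis of the much more labile silyl ester leaves the phenol masked for the coupling.

Step 10
Reactants: 12; 14
Product: 15 the C6 4-(TBSO)benzoate of 12 with the 4-OH free
Conditions: 14 (1.5 equiv), EDC·HCl, DMAP, CH2Cl2, rt → 35 °C
Reagents that add atoms: 14, CC(C)(C)[Si](C)(C)Oc1ccc(cc1)C(=O)O
Why: Steglich esterification acylates only the secondary 6α-OH with retention at C6, because the tertiary 4-OH flanked by i-Pr is inert.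

Step 11
Reactants: 15
Product: 16 the 8α,9α-epoxide of 15
Conditions: mCPBA (1.2 equiv), NaHCO3, CH2Cl2, 0 °C
Reagents that add atoms: mCPBA, OOC(=O)c1cccc(Cl)c1
Why: In this Prilezhaev epoxidation the trans-fused chair cycloheptene tilts C8=C9 toward the β side, so its inner (β) face lies under the axial 15-Me and the peracid attacks the open outer α face to set (8R,9S), while the buffer prevents acid-induced transannular opening by 4-OH.

Step 12
Reactants: 16
Product: 17 target
Conditions: TBAF/AcOH (1.1 equiv each), THF, 0 °C
Reagents that add atoms: none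
Why: Buffered fluoride cleaves the aryl silyl ether within minutes and leaves the hindered benzoate, the epoxide and the tertiary alcohol untouched.

**Compound list**
1 | 3-methylcyclopent-2-en-1-one | CC1=CC(=O)CC1 | starting material
2 | allyltrimethylsilane | C=CC[Si](C)(C)C | starting material
3 | (R)-3-allyl-3-methylcyclopentan-1-one | C=CC[C@@]1(C)CCC(=O)C1 | intermediate
4 | isobutyryl chloride | CC(C)C(=O)Cl | starting material
5 | (4S)-4-allyl-4-methyl-2-(2-methylpropanoyl)cyclopentan-1-one | CC(C)C(=O)C1C[C@](C)(CC=C)CC1=O | intermediate
6 | (3R)-3-allyl-3,7-dimethyl-6-oxooctanoic acid | CC(C)C(=O)CC[C@](C)(CC=C)CC(=O)O | intermediate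
7 | (1R,2R,5R)-2-allyl-5-isopropyl-2-methyl-6-oxabicyclo[3.2.0]heptan-7-one | CC(C)[C@]12CC[C@](C)(CC=C)[C@H]1C(=O)O2 | intermediate
8 | (1R,2S,3R)-3-allyl-2-(hydroxymethyl)-1-isopropyl-3-methylcyclopentan-1-ol | CC(C)[C@]1(O)CC[C@](C)(CC=C)[C@H]1CO | intermediate
9 | (1R,2R,5R)-2-allyl-5-hydroxy-5-isopropyl-2-methylcyclopentane-1-carbaldehyde | CC(C)[C@]1(O)CC[C@](C)(CC=C)[C@H]1C=O | intermediate
10 | tributyl(2-methylallyl)stannane | C=C(C)C[Sn](CCCC)(CCCC)CCCC | starting material
11 | (1R,2S,3R)-3-allyl-2-[(1S)-1-hydroxy-3-methylbut-3-enyl]-1-isopropyl-3-methylcyclopentan-1-ol | CC(C)[C@]1(O)CC[C@](C)(CC=C)[C@H]1[C@@H](O)CC(C)=C | intermediate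
12 | (3R,3aS,4S,8aR)-3-isopropyl-6,8a-dimethyl-1,2,3,3a,4,5,8,8a-octahydroazulene-3,4-diol | CC(C)[C@]1(O)CC[C@]2(C)CC=C(C)C[C@H](O)[C@H]21 | intermediate
13 | 4-hydroxybenzoic acid | OC(=O)c1ccc(O)cc1 | starting material
14 | 4-(tert-butyldimethylsilyloxy)benzoic acid | CC(C)(C)[Si](C)(C)Oc1ccc(cc1)C(=O)O | intermediate
15 | C6 4-(TBSO)benzoate of 12 | CC(C)[C@]1(O)CC[C@]2(C)CC=C(C)C[C@H](OC(=O)c3ccc(O[Si](C)(C)C(C)(C)C)cc3)[C@H]21 | intermediate
16 | 4′-O-TBS ether of the target | CC(C)[C@]1(O)CC[C@]2(C)C[C@@H]3O[C@]3(C)C[C@H](OC(=O)c3ccc(O[Si](C)(C)C(C)(C)C)cc3)[C@H]21 | intermediate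
17 | target | CC(C)[C@]1(O)CC[C@]2(C)C[C@@H]3O[C@]3(C)C[C@H](OC(=O)c3ccc(O)cc3)[C@H]21 | target

**Totals**
- Total steps: 12.
- Longest linear sequence: 11 (steps 1–8 and 10–12).

**Three steps most likely to fail**
1. **Step 1 (the proposed new reaction).**
   - Risk: allyl-TMS may be too weak a nucleophile for the hindered β-carbon, or face discrimination on such a small flat cation may be insufficient.
   - Fallback (known chemistry): carry out a Ti(IV)/BINOL-catalysed asymmetric 1,2-allylation of 1 with tetraallylstannane to give (R)-1-allyl-3-methylcyclopent-2-en-1-ol. Then run an anionic oxy-Cope rearrangement (KH, 18-crown-6, THF). The allyl group migrates suprafacially from C1 to C3 of the ring and gives (R)-3 with chirality transfer.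
2. **Step 4 (aldol-lactonisation).**
   - Risk: a neopentyl enolate carbon combined with an isopropyl ketone may react slowly. That could lead to decomposition of the activated acid or to eroded dr.
   - Fallback: abandon the ring-opening/re-closure logic and keep the ring of 3.
     - Use the regiospecific TMS enol ether from step 1 directly in a BF3·OEt2 Mukaiyama aldol with 3-methylbut-3-enal, then silylate the C6-OH.
     - Close the seven-membered ring by RCM and equilibrate C5 to the trans-hydroazulenone.
     - Add isopropenyl-CeCl2 to the C4 ketone from the α face, opposite 15-Me.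
     - Hydrogenate the isopropenyl group selectively with Wilkinson's catalyst.
3. **Step 7 (chelation-controlled methallylation).**
   - Risk: the hindered tertiary OH may chelate poorly, which would give the C6 epimer, or Lewis-acid-induced retro-aldol may occur.
   - Fallback: switch from substrate control to reagent control. Cap the 4-OH as its TMS ether and use Brown's B-methallyldiisopinocampheylborane (antipode chosen for 6S). Remove the TMS group during oxidative work-up, then continue with RCM as planned.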